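## Retrosynthetic overview

- The route rests on C2, the only stereocentre. It is the β-carbon of the O1–C2–C3–C4(=O) unit of ring C and carries catechol ring B. The C2–C1' bond is therefore cut to a flat 4H-chromen-4-one and an arylboronic acid, to be joined by a ligand-controlled 1,4-addition.
- The C8 chain is cut at its ArCH2–CH= bond into a C8 benzylic carbonate and a (Z)-alkenyl boronate. The Z geometry comes from anti-carbomagnesiation of propargyl alcohol.
- The C8 carbon is put in place by an aromatic Claisen rearrangement on the bought ring A. The allyl group is then trimmed to CHO and reduced to CH2OH.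
- Ring order: A is bought, ring C is closed as the pyranone from an enaminone, the side chain is coupled on, ring B is attached last at C2, and acidic unmasking ends the route.

Key step: step 16

Remark: the (S)-antipode of the biaryl bisphosphine is assigned from the quadrant model for rhodium-catalysed additions to cyclic enones. The sense is to be checked on the first run, and the mirror-image ligand is equally available.

## Route

Step 1
Reactants: 1 2',6'-dihydroxy-4'-methoxyacetophenone
Product: 2 2'-allyloxy-6'-hydroxy-4'-methoxyacetophenone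
Conditions: allyl bromide (1.05 equiv), K2CO3 (1.1 equiv), acetone, reflux
Reagents that add atoms: allyl bromide C=CCBr
Why: Williamson etherification with one equivalent of halide should stop at the mono-ether, because the remaining phenol is held in a hydrogen bond to the acetyl oxygen and is much less nucleophilic.

Step 2
Reactants: 2 2'-allyloxy-6'-hydroxy-4'-methoxyacetophenone
Product: 3 2'-allyloxy-4'-methoxy-6'-(methoxymethoxy)acetophenone
Conditions: NaH (1.2 equiv), DMF, 0 °C; MOMCl (1.3 equiv), 0 °C → rt
Reagents that add atoms: chloromethyl methyl ether COCCl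
Why: Irreversible deprotonation breaks the chelate so that the phenoxide is O-alkylated by MOMCl (acetal protection), which leaves the allyl ether as the only group able to migrate.

Step 3
Reactants: 3 2'-allyloxy-4'-methoxy-6'-(methoxymethoxy)acetophenone
Product: 5 3'-allyl-2'-hydroxy-4'-methoxy-6'-(methoxymethoxy)acetophenone, via 6-allylcyclohexa-2,4-dienone 4 (not isolated)
Conditions: PhNEt2, 195–200 °C, sealed tube, Ar
Reagents that add atoms: none
Why: The aromatic Claisen rearrangement ([3,3] shift, then tautomerisation of 4) can deliver the allyl group only to C3', the one ortho carbon bearing hydrogen, and the basic solvent protects the MOM acetal.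

Step 4
Reactants: 5 3'-allyl-2'-hydroxy-4'-methoxy-6'-(methoxymethoxy)acetophenone
Product: 6 (E)-1-[3-allyl-2-hydroxy-4-methoxy-6-(methoxymethoxy)phenyl]-3-(dimethylamino)prop-2-en-1-one
Conditions: Me2NCH(OMe)2 (3 equiv), toluene, 100 °C
Reagents that add atoms: N,N-dimethylformamide dimethyl acetal COC(OC)N(C)C
Why: Condensation of the acetyl methyl group with the amide acetal (enaminone formation) is routine for 2'-hydroxyacetophenones, whose chelated phenol is not methylated under these conditions.

Step 5
Reactants: 6 (E)-1-[3-allyl-2-hydroxy-4-methoxy-6-(methoxymethoxy)phenyl]-3-(dimethylamino)prop-2-en-1-one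
Product: 8 8-allyl-7-methoxy-5-(methoxymethoxy)-4H-chromen-4-one, via 2-(dimethylamino)chroman-4-one 7 (not isolated)
Conditions: AcOH (3 equiv), toluene, 60 °C
Reagents that add atoms: none
Why: Weak-acid-promoted 6-endo addition of the phenol to the enaminone β-carbon and loss of dimethylamine (enaminone-to-chromone cyclisation) closes the pyranone ring, and acetic acid is used instead of mineral acid so that the aryl MOM acetal should stay in place.

Step 6
Reactants: 8 8-allyl-7-methoxy-5-(methoxymethoxy)-4H-chromen-4-one
Product: 9 7-methoxy-5-(methoxymethoxy)-8-[(E)-prop-1-enyl]-4H-chromen-4-one (E expected to prevail; the Z isomer serves equally)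
Conditions: RuHCl(CO)(PPh3)3 (5 mol %), toluene, 100 °C
Reagents that add atoms: none
Why: Ruthenium-hydride alkene migration (insertion, then β-hydride elimination) brings the double bond into conjugation with the arene under neutral conditions, which avoids the strong bases that would open the chromone ring.

Step 7
Reactants: 9 7-methoxy-5-(methoxymethoxy)-8-[(E)-prop-1-enyl]-4H-chromen-4-one
Product: 11 7-methoxy-5-(methoxymethoxy)-4-oxo-4H-chromene-8-carbaldehyde, via vicinal diol 10 (not isolated)
Conditions: OsO4 (2 mol %), NaIO4 (4 equiv), 2,6-lutidine (2 equiv), dioxane/H2O 3:1, rt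
Reagents that add atoms: osmium tetroxide O=[Os](=O)(=O)=O (catalytic oxygen carrier); sodium periodate [Na+].[O-]I(=O)(=O)=O (terminal oxidant)
Why: In this Lemieux–Johnson cleavage OsO4 should dihydroxylate the electron-rich styrenic alkene far faster than the electron-poor vinylogous-ester C2=C3 bond, periodate then cleaves diol 10, and lutidine keeps the medium non-acidic.

Step 8
Reactants: 11 7-methoxy-5-(methoxymethoxy)-4-oxo-4H-chromene-8-carbaldehyde
Product: 12 8-(hydroxymethyl)-7-methoxy-5-(methoxymethoxy)-4H-chromen-4-one
Conditions: NaBH4 (0.6 equiv), CH2Cl2/MeOH 2:1, −40 → −10 °C; acetone, then aq. NH4Cl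
Reagents that add atoms: none
Why: At low temperature borohydride reduces the aldehyde much faster than the donor-stabilised vinylogous-ester carbonyl of the chromone (chemoselective 1,2-reduction).

Step 9
Reactants: 12 8-(hydroxymethyl)-7-methoxy-5-(methoxymethoxy)-4H-chromen-4-one
Product: 13 [7-methoxy-5-(methoxymethoxy)-4-oxo-4H-chromen-8-yl]methyl methyl carbonate
Conditions: ClCO2Me (1.5 equiv), pyridine (3 equiv), CH2Cl2, 0 °C; Et3N-washed silica
Reagents that add atoms: methyl chloroformate COC(=O)Cl
Why: O-acylation of the primary benzylic alcohol installs a leaving group that should be isolable, because the three ring oxygens are cross-conjugated with the C4 carbonyl, yet it still ionises readily on Pd(0).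

Step 10
Reactants: 14 propargyl alcohol
Product: 16 (Z)-3-iodo-2-methylprop-2-en-1-ol, via (Z)-alkenylmagnesium alkoxide 15 (not isolated)
Conditions: MeMgBr (2.5 equiv), CuI (10 mol %), THF, −10 °C → rt; I2 (1.6 equiv), THF, −10 → 0 °C; aq. NH4Cl
Reagents that add atoms: methylmagnesium bromide C[Mg]Br; iodine II
Why: Copper-catalysed anti-carbomagnesiation of the propargylic alkoxide puts methyl on the internal carbon and magnesium on the terminal carbon cis to CH2O in a five-membered chelate, and iodinolysis with retention fixes the Z geometry.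

Step 11
Reactants: 16 (Z)-3-iodo-2-methylprop-2-en-1-ol
Product: 17 (Z)-tert-butyl[(3-iodo-2-methylallyl)oxy]dimethylsilane
Conditions: TBSCl (1.2 equiv), imidazole (2 equiv), CH2Cl2, 0 °C → rt
Reagents that add atoms: tert-butyldimethylsilyl chloride CC(C)(C)[Si](C)(C)Cl
Why: Imidazole-promoted silylation of a primary alcohol is routine and does not touch the alkenyl iodide or its geometry.

Step 12
Reactants: 17 (Z)-tert-butyl[(3-iodo-2-methylallyl)oxy]dimethylsilane
Product: 18 (Z)-tert-butyldimethyl{[2-methyl-3-(4,4,5,5-tetramethyl-1,3,2-dioxaborolan-2-yl)allyl]oxy}silane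
Conditions: B2pin2 (1.1 equiv), PdCl2(PPh3)2 (3 mol %), PPh3 (6 mol %), KOPh (1.5 equiv), toluene, 50 °C
Reagents that add atoms: bis(pinacolato)diboron CC1(C)OB(OC1(C)C)B1OC(C)(C)C(C)(C)O1
Why: Miyaura borylation of the alkenyl iodide proceeds with retention of geometry and avoids an alkenyllithium, which would be prone to 1,4 O-to-C silyl migration in this cis-silyloxymethyl arrangement.

Step 13
Reactants: 13 [7-methoxy-5-(methoxymethoxy)-4-oxo-4H-chromen-8-yl]methyl methyl carbonate; 18 (Z)-alkenyl pinacol boronate
Product: 19 8-[(Z)-4-(tert-butyldimethylsilyloxy)-3-methylbut-2-enyl]-7-methoxy-5-(methoxymethoxy)-4H-chromen-4-one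
Conditions: 18 (1.3 equiv), [Pd(η3-C3H5)Cl]2 (2.5 mol %), Ph2P(CH2)5PPh2 (5.5 mol %), K2CO3 (1.5 equiv), DMF, 70 °C
Reagents that add atoms: none
Why: In this Suzuki–Miyaura coupling of a benzylic carbonate, Pd(0) with a wide-bite-angle bisphosphine ionises the carbonate, CO2 loss leaves a benzylpalladium methoxide that transmetalates with the alkenyl boronate, reductive elimination retains the Z geometry, and C2-unsubstituted chromones tolerate carbonate-base Suzuki conditions.

Step 14
Reactants: 20 4-bromocatechol
Product: 21 4-bromo-1,2-bis(methoxymethoxy)benzene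
Conditions: MOMCl (2.6 equiv), i-Pr2NEt (3.5 equiv), CH2Cl2, 0 °C → rt
Reagents that add atoms: chloromethyl methyl ether COCCl
Why: Both unhindered, non-chelated phenols are alkylated under amine-base MOM protection, which gives acetals that withstand organolithium chemistry.

Step 15
Reactants: 21 4-bromo-1,2-bis(methoxymethoxy)benzene
Product: 24 3,4-bis(methoxymethoxy)phenylboronic acid, via aryllithium 22 (not isolated), via lithium aryltriisopropoxyborate 23 (not isolated)
Conditions: n-BuLi (1.05 equiv), THF, −78 °C; B(Oi-Pr)3 (1.5 equiv), −78 °C → rt; AcOH (1.1 equiv)/H2O, 0 °C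
Reagents that add atoms: triisopropyl borate CC(C)OB(OC(C)C)OC(C)C; water O
Why: Bromine–lithium exchange at −78 °C outruns MOM-directed ortho-lithiation, the aryllithium is trapped as the borate, and hydrolysis with dilute acetic acid frees the boronic acid without harming the acetals.

Step 16
Reactants: 19 8-[(Z)-4-(tert-butyldimethylsilyloxy)-3-methylbut-2-enyl]-7-methoxy-5-(methoxymethoxy)-4H-chromen-4-one; 24 3,4-bis(methoxymethoxy)phenylboronic acid
Product: 25 (2S)-2-[3,4-bis(methoxymethoxy)phenyl]-8-[(Z)-4-(tert-butyldimethylsilyloxy)-3-methylbut-2-enyl]-7-methoxy-5-(methoxymethoxy)chroman-4-one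
Conditions: 24 (2.5 equiv), preformed diene-free [Rh(OH){(S)-MeO-F12-BIPHEP}]2 (3 mol % Rh; ligand = (S)-2,2'-bis[bis(3,4,5-trifluorophenyl)phosphino]-6,6'-dimethoxybiphenyl), CH2Cl2/H2O 10:1, 20–25 °C
Reagents that add atoms: none
Why: Transmetalation of 24 to the Rh(I) hydroxide gives an aryl–rhodium species, the chromone C2=C3 bond binds, enantio-determining migratory insertion forms the C2–C1' bond, and water hydrolyses the oxa-π-allyl rhodium enolate to release 25 and regenerate Rh–OH. The closest known reaction type is the Hayashi–Miyaura asymmetric 1,4-addition of arylboronic acids, which has been extended to 4H-chromen-4-ones, 5,7-dioxygenated ones included, with electron-poor biaryl bisphosphines. No ring is closed, since ring C is already present. C2 is the only new stereocentre, and because 19 is achiral and planar its configuration is set solely by the C2-symmetric ligand, whose (S)-antipode should leave open the approach that puts the aryl group on the face leading to 2S. The step needs enantiofacial selectivity, 1,4- over 1,2-addition and no second addition to the product ketone; these are secured by the single unhindered β-CH of the s-trans-locked vinylogous ester, the peri 5-OMOM group shielding C4 and the choice of CH2Cl2, while the trisubstituted side-chain alkene does not insert. The neutral room-temperature medium leaves the MOM and TBS groups intact and gives no retro-oxa-Michael path to racemisation, and the lower electrophilicity of the donor-rich chromone is met by the π-acidic ligand and excess boronic acid.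

Step 17
Reactants: 25 (2S)-protected flavanone
Product: 26 (2S)-2-(3,4-dihydroxyphenyl)-5-hydroxy-8-[(Z)-4-hydroxy-3-methylbut-2-enyl]-7-methoxychroman-4-one (CNP0246822.1)
Conditions: HCl in MeOH (ca. 1 M)/THF 2:1, 0 → 35 °C, Ar
Reagents that add atoms: none
Why: Acid-catalysed transacetalisation of the three aryl MOM groups and methanolysis of the primary silyl ether run without base, so C2 cannot epimerise through the chalcone, and the side chain should hold because ionisation of this allylic alcohol would give only a primary/secondary allyl cation with the methyl on the nodal carbon and no free phenol flanks the chain.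

## Compound list

1 | 2',6'-dihydroxy-4'-methoxyacetophenone | CC(=O)c1c(O)cc(OC)cc1O | starting material
2 | 2'-allyloxy-6'-hydroxy-4'-methoxyacetophenone | CC(=O)c1c(O)cc(OC)cc1OCC=C | intermediate
3 | 2'-allyloxy-4'-methoxy-6'-(methoxymethoxy)acetophenone | CC(=O)c1c(OCC=C)cc(OC)cc1OCOC | intermediate
4 | 2-acetyl-6-allyl-5-methoxy-3-(methoxymethoxy)cyclohexa-2,4-dien-1-one (racemic, not isolated) | CC(=O)C1=C(OCOC)C=C(OC)C(CC=C)C1=O | intermediate
5 | 3'-allyl-2'-hydroxy-4'-methoxy-6'-(methoxymethoxy)acetophenone | CC(=O)c1c(O)c(CC=C)c(OC)cc1OCOC | intermediate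
6 | (E)-1-[3-allyl-2-hydroxy-4-methoxy-6-(methoxymethoxy)phenyl]-3-(dimethylamino)prop-2-en-1-one | CN(C)/C=C/C(=O)c1c(O)c(CC=C)c(OC)cc1OCOC | intermediate
7 | 8-allyl-2-(dimethylamino)-7-methoxy-5-(methoxymethoxy)chroman-4-one (racemic, not isolated) | CN(C)C1CC(=O)c2c(OCOC)cc(OC)c(CC=C)c2O1 | intermediate
8 | 8-allyl-7-methoxy-5-(methoxymethoxy)-4H-chromen-4-one | O=c1ccoc2c(CC=C)c(OC)cc(OCOC)c12 | intermediate
9 | 7-methoxy-5-(methoxymethoxy)-8-[(E)-prop-1-enyl]-4H-chromen-4-one | O=c1ccoc2c(/C=C/C)c(OC)cc(OCOC)c12 | intermediate
10 | 8-(1,2-dihydroxypropyl)-7-methoxy-5-(methoxymethoxy)-4H-chromen-4-one (stereoisomer mixture, not isolated) | O=c1ccoc2c(C(O)C(C)O)c(OC)cc(OCOC)c12 | intermediate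
11 | 7-methoxy-5-(methoxymethoxy)-4-oxo-4H-chromene-8-carbaldehyde | O=Cc1c(OC)cc(OCOC)c2c(=O)ccoc12 | intermediate
12 | 8-(hydroxymethyl)-7-methoxy-5-(methoxymethoxy)-4H-chromen-4-one | OCc1c(OC)cc(OCOC)c2c(=O)ccoc12 | intermediate
13 | [7-methoxy-5-(methoxymethoxy)-4-oxo-4H-chromen-8-yl]methyl methyl carbonate | COC(=O)OCc1c(OC)cc(OCOC)c2c(=O)ccoc12 | intermediate
14 | propargyl alcohol | C#CCO | starting material
15 | (Z)-3-(bromomagnesio)-2-methylallyloxymagnesium bromide (not isolated) | Br[Mg]/C=C(/C)CO[Mg]Br | intermediate
16 | (Z)-3-iodo-2-methylprop-2-en-1-ol | I/C=C(/C)CO | intermediate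
17 | (Z)-tert-butyl[(3-iodo-2-methylallyl)oxy]dimethylsilane | I/C=C(/C)CO[Si](C)(C)C(C)(C)C | intermediate
18 | (Z)-tert-butyldimethyl{[2-methyl-3-(4,4,5,5-tetramethyl-1,3,2-dioxaborolan-2-yl)allyl]oxy}silane | CC1(C)OB(/C=C(/C)CO[Si](C)(C)C(C)(C)C)OC1(C)C | intermediate
19 | 8-[(Z)-4-(tert-butyldimethylsilyloxy)-3-methylbut-2-enyl]-7-methoxy-5-(methoxymethoxy)-4H-chromen-4-one | O=c1ccoc2c(C/C=C(/C)CO[Si](C)(C)C(C)(C)C)c(OC)cc(OCOC)c12 | intermediate
20 | 4-bromocatechol | Oc1ccc(Br)cc1O | starting material
21 | 4-bromo-1,2-bis(methoxymethoxy)benzene | COCOc1ccc(Br)cc1OCOC | intermediate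
22 | 3,4-bis(methoxymethoxy)phenyllithium (not isolated) | [Li]c1ccc(OCOC)c(OCOC)c1 | intermediate
23 | lithium [3,4-bis(methoxymethoxy)phenyl]triisopropoxyborate (not isolated) | [Li+].CC(C)O[B-](OC(C)C)(OC(C)C)c1ccc(OCOC)c(OCOC)c1 | intermediate
24 | 3,4-bis(methoxymethoxy)phenylboronic acid | COCOc1ccc(B(O)O)cc1OCOC | intermediate
25 | (2S)-2-[3,4-bis(methoxymethoxy)phenyl]-8-[(Z)-4-(tert-butyldimethylsilyloxy)-3-methylbut-2-enyl]-7-methoxy-5-(methoxymethoxy)chroman-4-one | COc1cc(OCOC)c2c(c1C/C=C(/C)CO[Si](C)(C)C(C)(C)C)O[C@H](c1ccc(OCOC)c(OCOC)c1)CC2=O | intermediate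
26 | (2S)-2-(3,4-dihydroxyphenyl)-5-hydroxy-8-[(Z)-4-hydroxy-3-methylbut-2-enyl]-7-methoxychroman-4-one | COc1cc(O)c2c(c1C/C=C(/C)CO)O[C@H](c1ccc(O)c(O)c1)CC2=O | target

Total step count: 17
Longest linear sequence: 12 steps (steps 1–9, 13, 16, 17, from 1 to 26)

## Steps most likely to fail

**Step 16.**
- What may go wrong: insertion into the donor-rich chromone may be slow, so that protodeboronation of the electron-rich boronic acid wins. The facial selectivity may also fall short.
- Fallback: enantiopurity is obtained by resolution instead of asymmetric C–C bond formation.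
  - The fallback sets out from 19 and 24. These are joined with the more active achiral catalyst [Rh(OH)(cod)]2 in dioxane/H2O at 50 °C to give the racemic protected flavanone F1.
  - F1 then undergoes kinetic resolution by Noyori–Ikariya asymmetric transfer hydrogenation (RuCl(p-cymene)[(R,R)-TsDPEN], HCO2H/Et3N, EtOAc, rt), stopped near half conversion.
  - The (2R)-ketone should be reduced to the cis-(2R,4R)-flavan-4-ol F2, which is removed by chromatography.
  - The unreacted ketone is 25, where the route is rejoined.

**Step 13.**
- What may go wrong: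
  - The carbonate may ionise or solvolyse early.
  - The liberated methoxide may capture the benzylpalladium species.
  - Benzyl homocoupling may compete.
  - Transmetalation of the hindered Z-boronate may be slow.
  - The new alkene may migrate into conjugation.
- Fallback: the polarity of the coupling is reversed, and compounds 13 and 18 are bypassed.
  - The fallback sets out from 12. MsCl, Et3N and LiCl in THF at 0 °C should give the 8-(chloromethyl)chromone F3.
  - LiCl-assisted zinc insertion (Zn dust, THF, rt) turns F3 into the benzylic zinc chloride F4.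
  - Negishi coupling of F4 with alkenyl iodide 17 (Pd(OAc)2/SPhos, THF, rt), stereoretentive at the alkene, comes back to the route at 19.

**Step 17.**
- What may go wrong: cleavage of the catechol MOM groups may stay incomplete at the temperature the side chain tolerates. Alternatively, acid may induce allylic substitution or Z-to-E scrambling once the alcohol is free.
- Fallback: a staged, non-protic unmasking in which the silyl ether guards the allylic position while the acetals are removed.
  - The fallback sets out from 25. ZnBr2 and n-PrSH in CH2Cl2 at 0 °C (thiol-assisted Lewis-acid MOM cleavage) should give the triphenolic side-chain silyl ether F5.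
  - HF·pyridine in THF/pyridine at 0 °C then removes the TBS group and arrives at 26.

## Further compounds

F1 | step 16 | racemic 2-[3,4-bis(methoxymethoxy)phenyl]-8-[(Z)-4-(tert-butyldimethylsilyloxy)-3-methylbut-2-enyl]-7-methoxy-5-(methoxymethoxy)chroman-4-one | COc1cc(OCOC)c2c(c1C/C=C(/C)CO[Si](C)(C)C(C)(C)C)OC(c1ccc(OCOC)c(OCOC)c1)CC2=O
F2 | step 16 | (2R,4R)-2-[3,4-bis(methoxymethoxy)phenyl]-8-[(Z)-4-(tert-butyldimethylsilyloxy)-3-methylbut-2-enyl]-7-methoxy-5-(methoxymethoxy)chroman-4-ol | COc1cc(OCOC)c2c(c1C/C=C(/C)CO[Si](C)(C)C(C)(C)C)O[C@@H](c1ccc(OCOC)c(OCOC)c1)C[C@H]2O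
F3 | step 13 | 8-(chloromethyl)-7-methoxy-5-(methoxymethoxy)-4H-chromen-4-one | ClCc1c(OC)cc(OCOC)c2c(=O)ccoc12
F4 | step 13 | {[7-methoxy-5-(methoxymethoxy)-4-oxo-4H-chromen-8-yl]methyl}zinc chloride | Cl[Zn]Cc1c(OC)cc(OCOC)c2c(=O)ccoc12
F5 | step 17 | (2S)-8-[(Z)-4-(tert-butyldimethylsilyloxy)-3-methylbut-2-enyl]-2-(3,4-dihydroxyphenyl)-5-hydroxy-7-methoxychroman-4-one | COc1cc(O)c2c(c1C/C=C(/C)CO[Si](C)(C)C(C)(C)C)O[C@H](c1ccc(O)c(O)c1)CC2=O
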